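The route rests on disconnecting the C6–O1 bond of the 1,2-dioxane ring (ring atoms O1, O2, C3, C4, C5, C6; C7 is the first side-chain carbon). The key step exploits that quaternary C6 is the more substituted end of a C6=C7 alkene placed 1,3 to the lactate-derived carbinol C4, while C3 sits at the aldehyde oxidation level. Iodonium activation lets a C3 methoxy hydroperoxide close the dioxane ring 6-exo, forming C6–O1 and the C6 stereocentre under C4 control in one operation. Its precursor is an open-chain (R)-tertiary alcohol flanked by a CH(OMe)OOH group and an (E)-trisubstituted alkene bearing the 9-phenylnonyl chain. The γ-lactone ring is annulated afterwards.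

Key step: step 10

Remark (assumption): dioxolanone 10 is carried forward as the pure cis isomer after crystallisation; the configurations at the peroxyacetal carbon C3 (compounds 15, 17–19) and at the iodine-bearing C7 (compound 17) have no bearing on the target.

Remark (design): the C4 hydroxyl of the cyclisation precursor is left unprotected. It can reach the activated alkene only through a four-membered closure or an anti-Markovnikov 5-endo attack, and it is needed free afterwards for the silicon tether.

Step 1
Reactants: 1 10-phenyldecanoic acid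
Product: 2 10-phenyldecan-1-ol
Conditions: LiAlH4, THF, 0 °C → reflux; H2O/aq. NaOH work-up
Reagents that add atoms: none
Why: LiAlH4 reduces the carboxylic acid to the primary alcohol (hydride reduction) and leaves the isolated phenyl ring untouched.

Step 2
Reactants: 2 10-phenyldecan-1-ol; 3 ethyl 2-(triphenylphosphoranylidene)propanoate
Product: 5 ethyl (2E)-2-methyl-12-phenyldodec-2-enoate, via 10-phenyldecanal 4 (not isolated)
Conditions: PhI(OAc)2, 2,2,6,6-tetramethylpiperidin-1-oxyl (TEMPO, cat.), CH2Cl2, rt; then 3, rt → 40 °C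
Reagents that add atoms: none
Why: The oxoammonium-mediated oxidation stops at the aldehyde, which undergoes a Wittig reaction in the same flask with the stabilised α-methyl ylide, whose reversible addition should deliver the (E)-trisubstituted enoate.

Step 3
Reactants: 5 ethyl (2E)-2-methyl-12-phenyldodec-2-enoate
Product: 6 (2E)-2-methyl-12-phenyldodec-2-en-1-ol
Conditions: i-Bu2AlH (2.5 equiv), CH2Cl2, −78 → 0 °C
Reagents that add atoms: none
Why: i-Bu2AlH reduces the conjugated ester by 1,2-hydride delivery to the allylic alcohol (ester reduction) without touching the alkene geometry.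

Step 4
Reactants: 6 (2E)-2-methyl-12-phenyldodec-2-en-1-ol
Product: 7 (2E)-1-bromo-2-methyl-12-phenyldodec-2-ene
Conditions: CBr4, PPh3, CH2Cl2, 0 °C
Reagents that add atoms: tetrabromomethane, BrC(Br)(Br)Br
Why: The Appel reaction converts the primary allylic alcohol into the bromide by SN2 displacement of the oxyphosphonium group at 0 °C, so neither allylic transposition nor E/Z scrambling is expected.

Step 5
Reactants: 8 (S)-lactic acid; 9 pivalaldehyde
Product: 10 (2S,5S)-2-tert-butyl-5-methyl-1,3-dioxolan-4-one (cis)
Conditions: p-TsOH·H2O (cat.), H2SO4 (cat.), pentane, reflux with azeotropic removal of water; recrystallisation from Et2O/pentane, −78 °C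
Reagents that add atoms: none
Why: Acid-catalysed acetalisation is reversible, so the new acetal centre C2 settles under thermodynamic control with the tert-butyl group cis to the lactate methyl group, and crystallisation should remove the minor trans isomer.

Step 6
Reactants: 10 (2S,5S)-2-tert-butyl-5-methyl-1,3-dioxolan-4-one; 7 (2E)-1-bromo-2-methyl-12-phenyldodec-2-ene
Product: 12 (2S,5R)-2-tert-butyl-5-methyl-5-[(2E)-2-methyl-12-phenyldodec-2-en-1-yl]-1,3-dioxolan-4-one, via lithium enolate 11 (not isolated)
Conditions: LiN(i-Pr)2, THF, −78 °C; then 7, THF/DMPU, −78 → −30 °C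
Reagents that add atoms: none
Why: Enolate alkylation under the self-regeneration-of-stereocentres principle: deprotonation makes the lactate carbon planar, the tert-butyl group on the acetal carbon shields one face, and the allylic bromide enters trans to it (SN2), which rebuilds the lactate centre as the (R)-configured quaternary carbinol carbon that becomes C4.

Step 7
Reactants: 12 (2S,5R)-2-tert-butyl-5-methyl-5-[(2E)-2-methyl-12-phenyldodec-2-en-1-yl]-1,3-dioxolan-4-one
Product: 13 (2R,4E)-2,4-dimethyl-14-phenyltetradec-4-ene-1,2-diol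
Conditions: LiAlH4, THF, 0 °C → rt
Reagents that add atoms: none
Why: LiAlH4 reduces the dioxolanone carbonyl (ester reduction), the ring collapses with loss of the pivalaldehyde unit as neopentyl alcohol, and the quaternary stereocentre is not involved.

Step 8
Reactants: 13 (2R,4E)-2,4-dimethyl-14-phenyltetradec-4-ene-1,2-diol
Product: 14 (2R,4E)-2-hydroxy-2,4-dimethyl-14-phenyltetradec-4-enal
Conditions: (COCl)2, DMSO, CH2Cl2, −78 °C; then Et3N, −78 → 0 °C
Reagents that add atoms: none
Why: Swern oxidation converts the primary hydroxyl into the aldehyde at low temperature without glycol cleavage, the tertiary hydroxyl cannot be oxidised and the quaternary α-carbon cannot epimerise.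

Step 9
Reactants: 14 (2R,4E)-2-hydroxy-2,4-dimethyl-14-phenyltetradec-4-enal
Product: 15 (2R,4E)-1-hydroperoxy-1-methoxy-2,4-dimethyl-14-phenyltetradec-4-en-2-ol (C1 epimers)
Conditions: urea·H2O2 (5 equiv), Sc(OTf)3 (10 mol %), MeOH, 0 °C → rt
Reagents that add atoms: urea–hydrogen peroxide, NC(N)=O.OO; methanol, CO
Why: Sc(OTf)3-catalysed peroxyacetalisation converts the aldehyde through its methanol hemiacetal and methoxycarbenium ion into the α-methoxy hydroperoxide, H2O2 being the better nucleophile (α-effect) while the unactivated alkene is inert to H2O2, and the new centre forms as both epimers, which is immaterial.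

Step 10
Reactants: 15 (2R,4E)-1-hydroperoxy-1-methoxy-2,4-dimethyl-14-phenyltetradec-4-en-2-ol; 16 N-iodosuccinimide
Product: 17 (4R,6S)-6-[(1R)-1-iodo-10-phenyldecyl]-3-methoxy-4,6-dimethyl-1,2-dioxan-4-ol (C3 epimers)
Conditions: 16 (1.3 equiv), CH2Cl2, 0 °C, dark
Reagents that add atoms: N-iodosuccinimide (16), O=C1CCC(=O)N1I
Why: N-Iodosuccinimide transfers iodonium reversibly to the electron-rich trisubstituted C6=C7 alkene, and the terminal oxygen O1 of the C3 hydroperoxide opens the iodonium ion at the tertiary carbon C6 anti to iodine, succinimide taking up the proton. The closest known reaction type is the halonium-induced cyclisation (iodoetherification, here iodoperoxidation) of unsaturated hydroperoxides and hydroperoxy acetals to 1,2-dioxanes. The 1,2-dioxane ring (O1–O2–C3–C4–C5–C6) closes in the 6-exo-trig mode, C7 with its iodine staying outside the ring. The new C6 stereocentre is controlled by the lactate-derived C4 centre through a chair-like transition state in which the C4 methyl group and the bulky iodonium carbon C7 are equatorial while the C4 hydroxyl and the C6 methyl group are axial, so that the C6 methyl group should end up cis to the C4 oxygen (6S here, 6R after deiodination); C7 is set anti to O1 and is erased in step 11. The step needs 6-exo attack at C6 over 7-endo attack at C7, which the Markovnikov bias of the trisubstituted iodonium ion secures, and it needs the hydroperoxide to win over the free C4 hydroxyl, which lacks the α-effect and could only close a four-membered ring at C6 or attack anti-Markovnikov at C7. Both C3 epimers cyclise and converge later at the planar peroxycarbenium ion.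

Step 11
Reactants: 17 (4R,6S)-6-[(1R)-1-iodo-10-phenyldecyl]-3-methoxy-4,6-dimethyl-1,2-dioxan-4-ol
Product: 18 (4R,6R)-3-methoxy-4,6-dimethyl-6-(10-phenyldecyl)-1,2-dioxan-4-ol (C3 epimers)
Conditions: Bu3SnH (3 equiv, about 1 M), Et3B (0.2 equiv)/air, toluene, 0 °C
Reagents that add atoms: none
Why: Radical-chain dehalogenation: the tributyltin radical abstracts iodine and the secondary C7 radical is quenched by concentrated Bu3SnH at low temperature faster than it can attack the neighbouring O–O bond (epoxide formation), so the peroxide and both quaternary centres should survive.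

Step 12
Reactants: 18 (4R,6R)-3-methoxy-4,6-dimethyl-6-(10-phenyldecyl)-1,2-dioxan-4-ol
Product: 19 (4R,6R)-4-{[dimethyl(prop-2-en-1-yl)silyl]oxy}-3-methoxy-4,6-dimethyl-6-(10-phenyldecyl)-1,2-dioxane (C3 epimers)
Conditions: CH2=CHCH2SiMe2Cl, imidazole, DMF, rt
Reagents that add atoms: allylchlorodimethylsilane, C=CC[Si](C)(C)Cl
Why: Silylation of the tertiary C4 hydroxyl with the small, imidazole-activated dimethylsilyl chloride (silyl ether formation) proceeds under a base too weak to trigger Kornblum–DeLaMare cleavage of the peroxyacetal.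

Step 13
Reactants: 19 (4R,6R)-4-{[dimethyl(prop-2-en-1-yl)silyl]oxy}-3-methoxy-4,6-dimethyl-6-(10-phenyldecyl)-1,2-dioxane
Product: 21 (3R,4R,6R)-4,6-dimethyl-6-(10-phenyldecyl)-3-(prop-2-en-1-yl)-1,2-dioxan-4-ol, via silyl triflate 20 (not isolated)
Conditions: Me3SiOTf (1.1 equiv), 2,6-di-tert-butyl-4-methylpyridine (0.2 equiv), CH2Cl2, −78 °C; then 1 M HCl, THF, 0 °C
Reagents that add atoms: none
Why: Hosomi–Sakurai allylation of a peroxycarbenium ion: Me3SiOTf removes the C3 methoxy group from either C3 epimer and the allylsilane tethered to the C4 oxygen delivers its γ-carbon through a seven-membered transition state to the same face as that oxygen, which sets C3 as R with the allyl group cis to the C4 oxygen, before acid hydrolysis of the silyl triflate frees the hydroxyl.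

Step 14
Reactants: 21 (3R,4R,6R)-4,6-dimethyl-6-(10-phenyldecyl)-3-(prop-2-en-1-yl)-1,2-dioxan-4-ol
Product: 24 (3R,4aR,7aR)-3,4a-dimethyl-3-(10-phenyldecyl)hexahydrofuro[3,2-c][1,2]dioxin-6-ol (both anomers), via secondary ozonide 22 (not isolated), via hydroxy aldehyde 23 (not isolated)
Conditions: O3, CH2Cl2, −78 °C (Sudan Red 7B end-point); then Me2S, −78 °C → rt
Reagents that add atoms: ozone, [O-][O+]=O
Why: Criegee ozonolysis cleaves the only alkene (the indicator dye prevents attack on the phenyl ring), Me2S reduces the ozonide but not the dialkyl peroxide, and the aldehyde is captured by the cis C4 hydroxyl as the five-membered lactol.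

Step 15
Reactants: 24 (3R,4aR,7aR)-3,4a-dimethyl-3-(10-phenyldecyl)hexahydrofuro[3,2-c][1,2]dioxin-6-ol
Product: 25 (3R,4aR,7aR)-3,4a-dimethyl-3-(10-phenyldecyl)tetrahydro-3H-furo[3,2-c][1,2]dioxin-6(4H)-one (target, cis-fused dioxane γ-lactone)
Conditions: PhI(OAc)2, 2,2,6,6-tetramethylpiperidin-1-oxyl (TEMPO, cat.), CH2Cl2, rt
Reagents that add atoms: none
Why: Oxoammonium (TEMPO) oxidation of the lactol C–H gives the γ-lactone under neutral conditions that spare the peroxide and avoid base-induced β-elimination at C3, no stereocentre being touched.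

Compound list
1 | 10-phenyldecanoic acid | OC(=O)CCCCCCCCCc1ccccc1 | starting material
2 | 10-phenyldecan-1-ol | OCCCCCCCCCCc1ccccc1 | intermediate
3 | ethyl 2-(triphenylphosphoranylidene)propanoate | CCOC(=O)C(C)=P(c1ccccc1)(c1ccccc1)c1ccccc1 | starting material
4 | 10-phenyldecanal | O=CCCCCCCCCCc1ccccc1 | intermediate
5 | ethyl (2E)-2-methyl-12-phenyldodec-2-enoate | CCOC(=O)/C(C)=C/CCCCCCCCCc1ccccc1 | intermediate
6 | (2E)-2-methyl-12-phenyldodec-2-en-1-ol | OC/C(C)=C/CCCCCCCCCc1ccccc1 | intermediate
7 | (2E)-1-bromo-2-methyl-12-phenyldodec-2-ene | BrC/C(C)=C/CCCCCCCCCc1ccccc1 | intermediate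
8 | (S)-lactic acid | C[C@H](O)C(=O)O | starting material
9 | pivalaldehyde | CC(C)(C)C=O | starting material
10 | (2S,5S)-2-tert-butyl-5-methyl-1,3-dioxolan-4-one | C[C@@H]1O[C@H](C(C)(C)C)OC1=O | intermediate
11 | lithium enolate of 10, lithium (2S)-2-tert-butyl-5-methyl-1,3-dioxol-4-olate | CC1=C([O-])O[C@@H](C(C)(C)C)O1.[Li+] | intermediate
12 | (2S,5R)-2-tert-butyl-5-methyl-5-[(2E)-2-methyl-12-phenyldodec-2-en-1-yl]-1,3-dioxolan-4-one | C[C@]1(C/C(C)=C/CCCCCCCCCc2ccccc2)O[C@H](C(C)(C)C)OC1=O | intermediate
13 | (2R,4E)-2,4-dimethyl-14-phenyltetradec-4-ene-1,2-diol | OC[C@](C)(O)C/C(C)=C/CCCCCCCCCc1ccccc1 | intermediate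
14 | (2R,4E)-2-hydroxy-2,4-dimethyl-14-phenyltetradec-4-enal | O=C[C@](C)(O)C/C(C)=C/CCCCCCCCCc1ccccc1 | intermediate
15 | (2R,4E)-1-hydroperoxy-1-methoxy-2,4-dimethyl-14-phenyltetradec-4-en-2-ol (C1 epimers) | COC(OO)[C@](C)(O)C/C(C)=C/CCCCCCCCCc1ccccc1 | intermediate
16 | N-iodosuccinimide | O=C1CCC(=O)N1I | starting material
17 | (4R,6S)-6-[(1R)-1-iodo-10-phenyldecyl]-3-methoxy-4,6-dimethyl-1,2-dioxan-4-ol (C3 epimers) | COC1OO[C@](C)([C@H](I)CCCCCCCCCc2ccccc2)C[C@@]1(C)O | intermediate
18 | (4R,6R)-3-methoxy-4,6-dimethyl-6-(10-phenyldecyl)-1,2-dioxan-4-ol (C3 epimers) | COC1OO[C@](C)(CCCCCCCCCCc2ccccc2)C[C@@]1(C)O | intermediate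
19 | (4R,6R)-4-{[dimethyl(prop-2-en-1-yl)silyl]oxy}-3-methoxy-4,6-dimethyl-6-(10-phenyldecyl)-1,2-dioxane (C3 epimers) | COC1OO[C@](C)(CCCCCCCCCCc2ccccc2)C[C@@]1(C)O[Si](C)(C)CC=C | intermediate
20 | (3R,4R,6R)-4,6-dimethyl-6-(10-phenyldecyl)-3-(prop-2-en-1-yl)-1,2-dioxan-4-yl dimethylsilyl triflate (Si–OTf) | C=CC[C@H]1OO[C@](C)(CCCCCCCCCCc2ccccc2)C[C@@]1(C)O[Si](C)(C)OS(=O)(=O)C(F)(F)F | intermediate
21 | (3R,4R,6R)-4,6-dimethyl-6-(10-phenyldecyl)-3-(prop-2-en-1-yl)-1,2-dioxan-4-ol | C=CC[C@H]1OO[C@](C)(CCCCCCCCCCc2ccccc2)C[C@@]1(C)O | intermediate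
22 | (3R,4R,6R)-4,6-dimethyl-6-(10-phenyldecyl)-3-(1,2,4-trioxolan-3-ylmethyl)-1,2-dioxan-4-ol | C1(OOCO1)C[C@H]2OO[C@](C)(CCCCCCCCCCc3ccccc3)C[C@@]2(C)O | intermediate
23 | 2-[(3R,4R,6R)-4-hydroxy-4,6-dimethyl-6-(10-phenyldecyl)-1,2-dioxan-3-yl]acetaldehyde | O=CC[C@H]1OO[C@](C)(CCCCCCCCCCc2ccccc2)C[C@@]1(C)O | intermediate
24 | (3R,4aR,7aR)-3,4a-dimethyl-3-(10-phenyldecyl)hexahydrofuro[3,2-c][1,2]dioxin-6-ol (both anomers) | OC1C[C@H]2OO[C@](C)(CCCCCCCCCCc3ccccc3)C[C@@]2(C)O1 | intermediate
25 | (3R,4aR,7aR)-3,4a-dimethyl-3-(10-phenyldecyl)tetrahydro-3H-furo[3,2-c][1,2]dioxin-6(4H)-one | C[C@@]1(CCCCCCCCCCc2ccccc2)C[C@@]2(C)OC(=O)C[C@H]2OO1 | target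

Total step count: 15. Longest linear sequence: 14 steps (steps 1–4 and 6–15, from 10-phenyldecanoic acid); the lactate branch joins after one step (step 5).

Steps most likely to fail

Step 10. The chair-like closure may discriminate the two alkene faces too weakly, so that the C6 epimer forms alongside the wanted isomer, or iodine may be transferred to the hydroperoxide oxygen instead of the alkene. The fallback sets out from 15 and replaces kinetic iodonium closure by reversible cycloperoxymercuration. Hg(OAc)2 with catalytic HClO4 in CH2Cl2 should let the ring-closed mercurials equilibrate towards the chair with the C4 methyl group and the C6 side chain both equatorial, giving the organomercurial (4R,6S)-6-[(1R)-1-(acetoxymercurio)-10-phenyldecyl]-3-methoxy-4,6-dimethyl-1,2-dioxan-4-ol F1. Reductive demercuration of F1 with NaBH4 in aqueous NaOH at 0 °C would then lead directly back to the route at 18, so that step 11 is not needed.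

Step 13. The silicon tether may be lost (protodesilylation of the allylsilane or Si–O cleavage by the Lewis acid) before the carbon–carbon bond forms, or ionisation may occur at the ring O2–C3 bond instead of by loss of methoxide.

Step 9. Perhydrolysis of the α-hydroxy aldehyde may stall at hemiacetal or dimethyl acetal mixtures, or the perhydrate may undergo oxidative cleavage of the C3–C4 bond. The fallback sets out from 14 and separates acetal formation from peroxide introduction. Trimethyl orthoformate with catalytic pyridinium p-toluenesulfonate in MeOH should give the dimethyl acetal (2R,4E)-1,1-dimethoxy-2,4-dimethyl-14-phenyltetradec-4-en-2-ol F2. Acid-catalysed exchange of one methoxy group of F2 with anhydrous ethereal H2O2 (catalytic camphorsulfonic acid, Et2O, 0 °C) would then return to the route at 15.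

Further compounds
F1 | step 10 | (4R,6S)-6-[(1R)-1-(acetoxymercurio)-10-phenyldecyl]-3-methoxy-4,6-dimethyl-1,2-dioxan-4-ol (C3 epimers) | COC1OO[C@](C)([C@H]([Hg]OC(C)=O)CCCCCCCCCc2ccccc2)C[C@@]1(C)O
F2 | step 9 | (2R,4E)-1,1-dimethoxy-2,4-dimethyl-14-phenyltetradec-4-en-2-ol | COC(OC)[C@](C)(O)C/C(C)=C/CCCCCCCCCc1ccccc1
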